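The numbers in the tables were computed on assumed constants, noise included.

How much of the starting material will be product in the theta flask at 92 min? Here is what I hand over.

| flask | starting material | reagent | catalyst | time |
|---|---|---|---|---|
| zeta | 0.400 M | 0.600 M | 0.00400 M |  |
| gamma | 0.240 M | 0.440 M | 0.00400 M |  |
| delta | 0.400 M | 0.600 M | 0.00800 M |  |
| eta | 0.400 M | 0.900 M | 0.00400 M |  |
| theta | 0.400 M | 0.600 M | 0.00400 M | 92 min |

| zeta run: time / min | zeta run: [product] / M | gamma run: time / min | gamma run: [product] / M | delta run: time / min | delta run: [product] / M | eta run: time / min | eta run: [product] / M |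
|---|---|---|---|---|---|---|---|
| 0.92 | 0.014 | 0.92 | 0.011 | 0.92 | 0.027 | 0.92 | 0.017 |
| 1.5 | 0.018 | 1.5 | 0.005 | 1.5 | 0.040 | 1.5 | 0.027 |
| 2.3 | 0.028 | 2.3 | 0.021 | 2.3 | 0.053 | 2.3 | 0.033 |
| 3.7 | 0.035 | 3.7 | 0.026 | 3.7 | 0.077 | 3.7 | 0.055 |
| 5.8 | 0.063 | 5.8 | 0.036 | 5.8 | 0.117 | 5.8 | 0.071 |
| 9.2 | 0.090 | 9.2 | 0.055 | 9.2 | 0.165 | 9.2 | 0.120 |
| 15 | 0.148 | 15 | 0.083 | 15 | 0.242 | 15 | 0.174 |
| 23 | 0.198 | 23 | 0.123 | 23 | 0.305 | 23 | 0.243 |

(scatter of a reading: 0.004 M)

- reaction order in [starting material] at the outset, round the charge of the zeta run, defined at two percent of the starting material turned into product (one fixed amount of product, the same in the runs compared)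
- reaction order in [reagent] at the outset, round the charge of the zeta run, defined at two percent of the starting material turned into product
- the gamma run starts with 0.160 M less of starting material and of reagent than the zeta run, and with no product. Compared where both hold the same amount of starting material, once fifteen percent of what the gamma run was charged with has turned into product, is the gamma run faster, slower or alike (within a tenth)?
- product in the theta run at 92 min, as a share of the starting material charged

- Overall: starting material + reagent -> product, with catalyst as catalyst.
- Constant volume, constant temperature.
- The analysis sees a species whether free or bound.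
- An order is taken over about fifteen percent of the charge, up and down.

Theta has the zeta charge, so zeta's curve continued is theta's curve, with starting material as the limiting reagent: the reagent charge is 1.50 of it. Zeta stops at 23 min, but delta holds twice the catalyst and seems to run on a clock that much faster: its 0.165 M at 9.2 min lies on zeta's curve between 0.148 M at 15 min and 0.198 M at 23 min. So I read delta's last point as zeta at 46.0 min, with 0.238 of the charge left, after 0.505 at 23 min.

I replace the bending curve by its mean. The mean loss constant, ln of one over the fraction left, divided by the time taken, is 0.0313 /min.

| Stretch of zeta's time | Fraction left at its end | Loss constant |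
|---|---|---|
| start to 23 min | 0.505 | 0.0297 /min |
| 23 min to 46.0 min | 0.238 | 0.0328 /min |
| start to 46.0 min | 0.238 | 0.0313 /min |

Run on the mean, theta keeps 0.0564 of its charge at 92 min, so 94.4% is turned. With the later row's constant after 46.0 min, I get 94.7%. That shift of 0.30 percentage points is smaller than the 1.00% of the charge by which one reading scatters. So expect about 94.4% in theta, and leave its catalyst alone: this reckoning is read on zeta's clock.

The forecast gives orders of 0.7 in starting material and 0.6 in reagent, gamma alike, and 93% for theta, taking as I do that “delta at 23 min equals zeta at 46 min”.

The simulation gives orders of 0.53 and 0.59, gamma alike, and 94.2% for theta.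

    catalyst + starting material ⇌ catalyst-substrate complex, settled at all times (3.490 /M)
    catalyst-substrate complex + reagent → product + catalyst (17.10 /M/min)
    catalyst + reagent ⇌ idle catalyst-reagent complex, settled at all times (1.400 /M)
    starting material + reagent ⇌ idle substrate-reagent adduct, settled at all times (0.9810 /M)

My 94.4% stands 0.20 points above the theta value. The order in reagent is as low as 0.59 because catalyst pairs with reagent to idle catalyst-reagent complex: the same flask without that pairing has an order of 0.91 in reagent. Carried to gamma, my constant puts a fraction 0.5 of the charge turned at ln(2) over 0.0313 /min, which is 22.1 min, and gamma's simulated time is 22.5 min.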